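**Retrosynthetic overview**

1. The target is a symmetric tetramer, ring F–CH2–ring P–CH2–ring P–CH2–ring F (F = enolised 2-propanoyl-4,4-dimethylcyclohexane-1,3,5-trione, P = propanoylphloroglucinol). The central CH2 is cut first: formaldehyde joins two F–CH2–P halves (13).
2. In each half the propanoyl group on ring F is removed (C-acylation of trione 11), and the phenols of ring P are masked as benzyl ethers.
3. Key disconnection: ring F is opened at the bond between the acyl-bearing carbon and its enolic neighbour, and at the bond between the CMe2 carbon and its enolic neighbour. This is a (3+3) annulation of a benzylmalonyl half-ester chloride (7) with the enol ether of 3-methylbutan-2-one (9).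
4. Enabling feature: the ring-F carbons C(OH)–C(CH2Ar)–C(OH) are a 2-substituted malonyl unit, and the other three, CMe2–C(=O)–C(acyl), are the α′, carbonyl and α carbons of a ketone. The CMe2 carbon has no hydrogen once acylated, so neither aromatisation nor a 2-pyranone is possible and the trione enolate is the only sink.
5. Ring order: ring P is bought (flopropione 1); ring F is built onto its side chain (step 6); then acylation, debenzylation and dimerisation.

Key step: step 6

Assumption (remark on the chemistry): the triketone rings are drawn in the enol tautomer of the target SMILES and all tautomers interconvert; the target is achiral, and the only stereocentre on the route (the malonyl CH of 6, 7 and 10) is racemic and is erased when that carbon becomes an enol carbon in 11.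

**Route**

Step 1
Reactants: 1 flopropione, 1-(2,4,6-trihydroxyphenyl)propan-1-one
Product: 2 2,4,6-trihydroxy-3-propanoylbenzaldehyde
Conditions: POCl3 (1.1 equiv), DMF (1.2 equiv), EtOAc, 0 °C to rt; then H2O, 50 °C
Reagents that add atoms: N,N-dimethylformamide CN(C)C=O; water O
Why: Vilsmeier–Haack formylation of the electron-rich phloroglucinol nucleus, in which the two free ring positions of 1 are equivalent and the first formyl group deactivates the ring against a second one.

Step 2
Reactants: 2 2,4,6-trihydroxy-3-propanoylbenzaldehyde
Product: 3 2,4,6-tris(benzyloxy)-3-propanoylbenzaldehyde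
Conditions: BnBr (3.6 equiv), K2CO3 (4 equiv), n-Bu4NI (cat.), DMF, 60 °C
Reagents that add atoms: benzyl bromide BrCc1ccccc1
Why: Williamson O-benzylation of the three phenoxides in a dipolar aprotic solvent, where O-alkylation of acylphloroglucinols should dominate over C-alkylation; benzyl is chosen because it is removed at the end by neutral hydrogenolysis.

Step 3
Reactants: 3 2,4,6-tris(benzyloxy)-3-propanoylbenzaldehyde; 4 Meldrum's acid (2,2-dimethyl-1,3-dioxane-4,6-dione)
Product: 5 2,2-dimethyl-5-{[2,4,6-tris(benzyloxy)-3-propanoylphenyl]methyl}-1,3-dioxane-4,6-dione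
Conditions: Hantzsch ester (diethyl 2,6-dimethyl-1,4-dihydropyridine-3,5-dicarboxylate, 1.1 equiv), L-proline (20 mol%), EtOH, rt
Reagents that add atoms: none
Why: Knoevenagel condensation followed in the same flask by conjugate transfer hydrogenation of the alkylidene Meldrum's acid (organocatalytic reductive alkylation), which should stop cleanly at the monoalkylated stage and leave the hindered aryl ketone alone.

Step 4
Reactants: 5 2,2-dimethyl-5-{[2,4,6-tris(benzyloxy)-3-propanoylphenyl]methyl}-1,3-dioxane-4,6-dione
Product: 7 methyl 3-chloro-3-oxo-2-{[2,4,6-tris(benzyloxy)-3-propanoylphenyl]methyl}propanoate (racemic), via malonic half ester 6 (not isolated)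
Conditions: MeOH, reflux; evaporate, toluene azeotrope; (COCl)2 (1.5 equiv), DMF (cat.), CH2Cl2, 0 °C to rt; evaporate
Reagents that add atoms: methanol CO; oxalyl chloride ClC(=O)C(=O)Cl
Why: Methanolysis of a monosubstituted Meldrum's acid gives the malonic half ester with loss of acetone, and chlorination of the free acid then differentiates the two malonyl carbonyls as a fast (chloride) and a slow (ester) acyl donor; the new stereocentre is racemic and is lost later.

Step 5
Reactants: 8 3-bromo-3-methylbutan-2-one
Product: 9 trimethyl[(3-methylbut-2-en-2-yl)oxy]silane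
Conditions: Zn dust, Me3SiCl, TMEDA, Et2O, 0 °C to rt; distil
Reagents that add atoms: chlorotrimethylsilane C[Si](C)(C)Cl
Why: Reformatsky-type zinc insertion into the tertiary C–Br bond should give the enolate at the gem-dimethyl carbon only, and O-silylation fixes it as the single tetrasubstituted enol ether regioisomer.

Step 6
Reactants: 7 methyl 3-chloro-3-oxo-2-{[2,4,6-tris(benzyloxy)-3-propanoylphenyl]methyl}propanoate; 9 trimethyl[(3-methylbut-2-en-2-yl)oxy]silane
Product: 11 3-hydroxy-4,4-dimethyl-2-{[2,4,6-tris(benzyloxy)-3-propanoylphenyl]methyl}cyclohex-2-ene-1,5-dione, via diketo ester 10 (not isolated)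
Conditions: 9 (2 equiv), ZnCl2 (0.2 equiv), CH2Cl2, −20 °C to rt; evaporate volatiles; KOtBu (4 equiv), THF, 0 to 40 °C; then 1 M HCl
Reagents that add atoms: none
Why: ZnCl2 activates acid chloride 7 and the tetrasubstituted enol ether carbon of 9 attacks it (Mukaiyama-type C-acylation, loss of Me3SiCl), which forms the bond between the CMe2 carbon and its enolic neighbour and gives the non-enolisable 2,2-dimethyl-1,3-diketone 10; KOtBu then turns the methyl ketone of 10 into its enolate, which attacks the methyl ester (Dieckmann condensation, loss of methoxide) and forms the bond between the future acyl-bearing carbon and the second enolic carbon. The closest known reaction types are the Effenberger α,α′-annulation of ketone enol ethers with malonyl chlorides to bridged cyclohexane-1,3,5-triones and the Dieckmann closure of methyl ketones onto esters that gives filicinic- and syncarpic-type triones. Ring F closes in the second stage by a 6-(enolendo)-exo-trig attack of the ketone enolate on the ester carbonyl. No stereocentre is created: the CMe2 carbon carries two identical groups and the racemic malonyl CH of 7 and 10 becomes an sp2 enol carbon in 11. The step needs acylation at the more substituted α-carbon first, C- instead of O-acylation, and a carbocycle instead of an enol lactone; the first is fixed by the regiodefined enol ether 9, the second by the neutral silyl enol ether/ZnCl2 manifold, and the third by the gem-dimethyl carbon, which rules out an aromatic 2-pyranone, together with an ester as second acyl group, so that any O-acylation stays reversible under alkoxide and the material should drain into the doubly enolised trione salt. The benzyl ethers keep the phenols out of the acylation, and the excess of the more nucleophilic enol ether should outcompete the hindered aromatic C–H.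

Step 7
Reactants: 11 3-hydroxy-4,4-dimethyl-2-{[2,4,6-tris(benzyloxy)-3-propanoylphenyl]methyl}cyclohex-2-ene-1,5-dione
Product: 12 3,5-dihydroxy-6,6-dimethyl-2-propanoyl-4-{[2,4,6-tris(benzyloxy)-3-propanoylphenyl]methyl}cyclohexa-2,4-dien-1-one
Conditions: EtCO2H (1.1 equiv), DCC (1.2 equiv), DMAP (0.3 equiv), CH2Cl2, rt
Reagents that add atoms: propanoic acid CCC(=O)O
Why: Steglich-type O-acylation followed by DMAP-mediated O-to-C acyl migration, the standard C-acylation of cyclic 1,3-diones, should end at the only free ring carbon because only there is the product a stabilised, hydrogen-bonded enolised triketone.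

Step 8
Reactants: 12 3,5-dihydroxy-6,6-dimethyl-2-propanoyl-4-{[2,4,6-tris(benzyloxy)-3-propanoylphenyl]methyl}cyclohexa-2,4-dien-1-one
Product: 13 3,5-dihydroxy-6,6-dimethyl-2-propanoyl-4-[(2,4,6-trihydroxy-3-propanoylphenyl)methyl]cyclohexa-2,4-dien-1-one
Conditions: H2 (1 atm), 10% Pd/C, EtOAc/MeOH, rt
Reagents that add atoms: none
Why: Catalytic hydrogenolysis of the three aryl benzyl ethers under neutral conditions, which should leave the hydrogen-bonded aryl ketone, the enolised triketone and the ArCH2–C bond untouched.

Step 9
Reactants: 13 3,5-dihydroxy-6,6-dimethyl-2-propanoyl-4-[(2,4,6-trihydroxy-3-propanoylphenyl)methyl]cyclohexa-2,4-dien-1-one (2 equiv)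
Product: 14 CNP0541376.0, bis{2,4,6-trihydroxy-3-propanoyl-5-[(2,6-dihydroxy-3,3-dimethyl-4-oxo-5-propanoylcyclohexa-1,5-dien-1-yl)methyl]phenyl}methane
Conditions: CH2O (37% aq., 0.5 equiv), 1% aq. KOH (2 equiv), 0 °C, short reaction time; then dilute HCl
Reagents that add atoms: formaldehyde C=O
Why: Base-mediated hydroxymethylation of the only free aromatic position of ring P, loss of water to the ortho-quinone methide and conjugate addition of a second phenoxide (the classical methylene bridging of acylphloroglucinols); ring F has no free position, so a single symmetric dimer should result.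

**Compound list**

1 | flopropione, 1-(2,4,6-trihydroxyphenyl)propan-1-one | CCC(=O)c1c(O)cc(O)cc1O | starting material
2 | 2,4,6-trihydroxy-3-propanoylbenzaldehyde | CCC(=O)c1c(O)cc(O)c(C=O)c1O | intermediate
3 | 2,4,6-tris(benzyloxy)-3-propanoylbenzaldehyde | CCC(=O)c1c(OCc2ccccc2)cc(OCc2ccccc2)c(C=O)c1OCc1ccccc1 | intermediate
4 | Meldrum's acid, 2,2-dimethyl-1,3-dioxane-4,6-dione | CC1(C)OC(=O)CC(=O)O1 | starting material
5 | 2,2-dimethyl-5-{[2,4,6-tris(benzyloxy)-3-propanoylphenyl]methyl}-1,3-dioxane-4,6-dione | CCC(=O)c1c(OCc2ccccc2)cc(OCc2ccccc2)c(CC2C(=O)OC(C)(C)OC2=O)c1OCc1ccccc1 | intermediate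
6 | 3-methoxy-3-oxo-2-{[2,4,6-tris(benzyloxy)-3-propanoylphenyl]methyl}propanoic acid (racemic, formed in the flask) | CCC(=O)c1c(OCc2ccccc2)cc(OCc2ccccc2)c(CC(C(=O)O)C(=O)OC)c1OCc1ccccc1 | intermediate
7 | methyl 3-chloro-3-oxo-2-{[2,4,6-tris(benzyloxy)-3-propanoylphenyl]methyl}propanoate (racemic) | CCC(=O)c1c(OCc2ccccc2)cc(OCc2ccccc2)c(CC(C(Cl)=O)C(=O)OC)c1OCc1ccccc1 | intermediate
8 | 3-bromo-3-methylbutan-2-one | CC(=O)C(C)(C)Br | starting material
9 | trimethyl[(3-methylbut-2-en-2-yl)oxy]silane | CC(C)=C(C)O[Si](C)(C)C | intermediate
10 | methyl 4,4-dimethyl-3,5-dioxo-2-{[2,4,6-tris(benzyloxy)-3-propanoylphenyl]methyl}hexanoate (racemic, formed in the flask) | CCC(=O)c1c(OCc2ccccc2)cc(OCc2ccccc2)c(CC(C(=O)OC)C(=O)C(C)(C)C(C)=O)c1OCc1ccccc1 | intermediate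
11 | 3-hydroxy-4,4-dimethyl-2-{[2,4,6-tris(benzyloxy)-3-propanoylphenyl]methyl}cyclohex-2-ene-1,5-dione | CCC(=O)c1c(OCc2ccccc2)cc(OCc2ccccc2)c(CC2=C(O)C(C)(C)C(=O)CC2=O)c1OCc1ccccc1 | intermediate
12 | 3,5-dihydroxy-6,6-dimethyl-2-propanoyl-4-{[2,4,6-tris(benzyloxy)-3-propanoylphenyl]methyl}cyclohexa-2,4-dien-1-one | CCC(=O)C1=C(O)C(Cc2c(OCc3ccccc3)cc(OCc3ccccc3)c(C(=O)CC)c2OCc2ccccc2)=C(O)C(C)(C)C1=O | intermediate
13 | 3,5-dihydroxy-6,6-dimethyl-2-propanoyl-4-[(2,4,6-trihydroxy-3-propanoylphenyl)methyl]cyclohexa-2,4-dien-1-one | CCC(=O)C1=C(O)C(Cc2c(O)cc(O)c(C(=O)CC)c2O)=C(O)C(C)(C)C1=O | intermediate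
14 | CNP0541376.0, bis{2,4,6-trihydroxy-3-propanoyl-5-[(2,6-dihydroxy-3,3-dimethyl-4-oxo-5-propanoylcyclohexa-1,5-dien-1-yl)methyl]phenyl}methane | CCC(=O)C1=C(O)C(Cc2c(O)c(Cc3c(O)c(CC4=C(O)C(C)(C)C(=O)C(C(=O)CC)=C4O)c(O)c(C(=O)CC)c3O)c(O)c(C(=O)CC)c2O)=C(O)C(C)(C)C1=O | target

**Step count and risks**

Total step count: 9. Longest linear sequence: 8 steps (1, 2, 3, 4, 6, 7, 8, 9, from flopropione); step 5 is a one-step branch.

Steps most likely to fail:

Step 6. In the first stage, O-acylation of the enol ether, dealkylative lactonisation of the acid chloride onto an ortho benzyloxy group, or Friedel–Crafts acylation of the free aromatic position may compete with C-acylation. In the second stage, enol-lactone formation or retro-Claisen cleavage of the 2,2-dimethyl-1,3-diketone may compete with C–C ring closure. The fallback gives up the annulation and brings ring F in ready-made. It sets out from aldehyde 3, which is condensed with an excess of filicinic acid F1 (made by the classical C,C-dimethylation of phloroglucinol with MeI and NaOMe) under the reductive Knoevenagel conditions of step 3 (L-proline, Hantzsch ester, EtOH, rt). Monoalkylation at one of the two equivalent ring CH2 groups of F1 should give trione 11, where the route is rejoined.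

Step 9. Under alkali the existing ArCH2–trione bridge may undergo retro-Michael cleavage and recombination (methylene scrambling), and over-condensation may compete with formation of the single new bridge. The fallback separates electrophile formation from coupling and avoids alkali. It sets out from 13, which is aminomethylated at the free aromatic position with dimethylmethylideneammonium iodide in MeCN to give the Mannich base F2. Heating F2 with one equivalent of 13 in dioxane should expel dimethylamine, generate the ortho-quinone methide and, by conjugate addition of the aromatic carbon of the second half, give 14, where the route is rejoined.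

Step 7. Acyl transfer may stop at an enol ester, or acylation may occur at the enol system flanking the benzylic carbon instead of at the ring CH2. The fallback introduces the propanoyl group before ring F is joined to ring P. It sets out from 1 and 3: flopropione 1 is C,C-dimethylated (MeI, NaOMe, MeOH) to propionylfilicinic acid F3, and reductive Knoevenagel alkylation of F3 with aldehyde 3 (L-proline, Hantzsch ester, EtOH) at its only free ring carbon should give 12 directly, where the route is rejoined.

**Further compounds**

F1 | step 6 | filicinic acid, 4,4-dimethylcyclohexane-1,3,5-trione | CC1(C)C(=O)CC(=O)CC1=O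
F2 | step 9 | 4-({3-[(dimethylamino)methyl]-2,4,6-trihydroxy-5-propanoylphenyl}methyl)-3,5-dihydroxy-6,6-dimethyl-2-propanoylcyclohexa-2,4-dien-1-one | CCC(=O)C1=C(O)C(Cc2c(O)c(CN(C)C)c(O)c(C(=O)CC)c2O)=C(O)C(C)(C)C1=O
F3 | step 7 | propionylfilicinic acid, 3,5-dihydroxy-6,6-dimethyl-2-propanoylcyclohexa-2,4-dien-1-one | CCC(=O)C1=C(O)C=C(O)C(C)(C)C1=O
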